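Late in a run I look first at where the product has come to rest, so I began this flask from its last hours. L meets E, which Q feeds across from the second phase, and the L.E formed can pass into X or be lost.

L 0.010 M; Q 3.00 equiv; time 5.0 h; volume of the second phase over the first 2.0

    L + E → L.E (k1 = 2.9 M⁻¹ min⁻¹)
    L.E ⇌ X, rate k2*([L.E] - [X]/K2) per volume of the first phase (K2 = 15, k2 = 0.015 min⁻¹)
    E ⇌ Q, rate k3*([E] - [Q]/K3) per volume of the first phase (K3 = 1.0, k3 = 1.1 min⁻¹)
    E → Z (k4 = 0.022 min⁻¹)
    L.E → J (k5 = 0.033 min⁻¹)
    L + L.E → L.L.E (k6 = 2.2 M⁻¹ min⁻¹)

- in percentages every species weighs as the L in it: one L.L.E counts as two
- for L.E the X are counted in
- in the second phase: Q, X; everything else is in the first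
- charges count per volume of the first phase; a concentration in a rate is the amount of a species over the volume of its own phase; every rate counts per litre of the first phase
- run time (flask): 5.0 h

- how much L.E and X together there is at 5.0 h, in percent of the L charged
- the change that raises the amount of L.E and X together at 5.0 h, in percent of the L charged most ("none" if none brings more than 2 percentage points) (east / south / south-west / none)
- amount of L.E and X together at 5.0 h, in percent of the L charged, after south

- east: doubling the transfer coefficient of step 3, all else as stated
- south: doubling the transfer coefficient of step 2, all else as stated
- south-west: doubling the amount of Q, all else as stated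

Two numbers did not seem to go together. At equilibrium, X over reaction-phase L.E in amounts is the partition ratio times the volume ratio, 30.0, so nearly all of the pair should sit in X. Yet the transfer into X, at 0.015 min⁻¹, runs at about half the exit to J, 0.033 min⁻¹. That ratio tells where L.E that survives ends up, and it does not tell how much survives, which is a matter of kinetic rather than thermodynamic control.

As the zero of my scale I took 3 equally fast exits from reaction-phase L.E, which would give X a third. Here the transfer, at 0.015 min⁻¹, is slower than the exit to J, 0.033 min⁻¹, and slower than the exit to L.L.E at charged [L], 0.0220 min⁻¹. So I defined the capture share, the transfer coefficient over the sum of these exits, as 21.4%. Taking the L as consumed, that share was my estimate of y. Doubling the transfer coefficient raised it to 35.3%, while east and south-west left it unchanged, so I chose south.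

The forecast gave 20% (17% to 23%), south, and 29% (25% to 33%) after that change, holding that “about a fifth of that reaches X”. Its figure after south was lower than mine.

The simulation gave 20.7% and south, which gained 11 percentage points, against 2.7 points for south-west and 0.009 points for east, with 31.3% after south. The forecast stood. My share lay 0.70 points above y and 4 points above the result after south.

In this flask the transfer of Q to E had 89% of its turnover up to 5.00 h behind it at 2.50 h, when L had fallen to 9.65% and X had risen to 19.6%. At 5.00 h X stood at 20.2%, nearly all of the L.E with X counted in, while J had gone from 45.3% to 50.0%. In the neighbour flask charged with 0.0025 M of L, the exit to L.L.E at charged [L] reckons at a quarter of its speed here, so the share is 28.0%, higher than 21.4%. With 44.9% of that L left, this gives 15.4%, and the simulation gave 14.4%.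

Its constants stand for no real mixture; the flask was simulated.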